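**Plan**
- Retrosynthesis: the four allyl ethers come off last; the C4 ketone comes from a C4 alcohol; the oxirane comes from the prenyl alkene; the C4 alcohol with the C3 centre comes from an isoflavone. The isoflavone is cut at O1–C8a and C3–C4 back to a 2'-fluorochalcone epoxide, and this is cut into a ring A acetophenone and a ring B benzaldehyde.
- Forward: rings A and B are bought as arenes; the chalcone chain is joined by aldol condensation and epoxidized; ring C then arises in one flask by a 1,2-aroyl shift (C3–C4) followed by fluoride displacement by the former epoxide oxygen (O1–C8a); the oxirane of the side chain is made afterwards.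
- Enabling features: ring B has oxygen at C4', para to C1', so the future C3 ionizes easily as a benzylic cation and accepts the migrating aroyl group. C8a of ring A is ortho to the C4 carbonyl and meta to the oxygens at C5 and C7, so a fluoride there is readily displaced.
- Stereochemistry: C3 (S) comes from asymmetric transfer hydrogenation of the isoflavone with dynamic kinetic resolution (catalyst control). It is carried at the C4 alcohol level, where it cannot epimerize, while the (R)-oxirane is set by Shi epoxidation (catalyst control).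
- All four phenols travel as allyl ethers and are freed at the end under neutral zerovalent-palladium conditions.

Key step: step 8

Remark: the chalcone epoxide is used as the racemic trans compound (one enantiomer drawn). The 2-formyl deoxybenzoin and the isoflavanone formed in the flask are drawn without configuration at C3, because these centres are erased or converged in steps 8 and 9.

Step 1
Reactants: 1 5-fluorobenzene-1,3-diol (5-fluororesorcinol)
Product: 2 1-(2-fluoro-4,6-dihydroxyphenyl)ethan-1-one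
Conditions: AcOH, ZnCl2, 140 °C
Reagents that add atoms: acetic acid, CC(=O)O
Why: Nencki-type Friedel–Crafts C-acylation of a resorcinol, expected at the carbon ortho to one hydroxyl and para to the other (the one flanked by fluorine), as with other 5-substituted resorcinols, which places fluorine ortho to the acetyl group.

Step 2
Reactants: 2 1-(2-fluoro-4,6-dihydroxyphenyl)ethan-1-one
Product: 3 1-[2-fluoro-4,6-bis(allyloxy)phenyl]ethan-1-one
Conditions: allyl bromide, K2CO3, DMF, 50 °C
Reagents that add atoms: allyl bromide, C=CCBr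
Why: Williamson etherification in which excess reagent in DMF also alkylates the chelated ortho hydroxyl, while the aryl fluoride should be inert to phenoxide at this temperature.

Step 3
Reactants: 4 3-bromo-4,5-dihydroxybenzaldehyde
Product: 5 3-bromo-4,5-bis(tert-butyldimethylsilyloxy)benzaldehyde
Conditions: TBSCl, imidazole, DMF, rt
Reagents that add atoms: tert-butyldimethylsilyl chloride, CC(C)(C)[Si](C)(C)Cl
Why: Standard silylation that masks the catechol for the cross-coupling, which aryl allyl ethers would not survive because zerovalent palladium ionizes them.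

Step 4
Reactants: 5 3-bromo-4,5-bis(tert-butyldimethylsilyloxy)benzaldehyde
Product: 6 3,4-bis(tert-butyldimethylsilyloxy)-5-(3-methylbut-2-en-1-yl)benzaldehyde
Conditions: tributyl(3-methylbut-2-en-1-yl)stannane, Pd(PPh3)4 (5 mol%), DMF, 95 °C
Reagents that add atoms: tributyl(3-methylbut-2-en-1-yl)stannane, CCCC[Sn](CCCC)(CCCC)CC=C(C)C
Why: Stille coupling in which the allylic stannane should transfer through its α-carbon to give the linear prenyl arene, under neutral conditions that leave the aryl silyl ethers and the aldehyde alone.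

Step 5
Reactants: 6 3,4-bis(tert-butyldimethylsilyloxy)-5-(3-methylbut-2-en-1-yl)benzaldehyde
Product: 8 3,4-bis(allyloxy)-5-(3-methylbut-2-en-1-yl)benzaldehyde, via bis(tetrabutylammonium) catecholate 7 (not isolated)
Conditions: TBAF (2.2 equiv), degassed THF, 0 °C; then allyl bromide (3 equiv), 0 °C to rt
Reagents that add atoms: allyl bromide, C=CCBr
Why: Fluoride desilylation gives the naked catecholate, which is O-allylated in the same flask (Williamson etherification), so the air-sensitive free catechol is never handled.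

Step 6
Reactants: 3 1-[2-fluoro-4,6-bis(allyloxy)phenyl]ethan-1-one; 8 3,4-bis(allyloxy)-5-(3-methylbut-2-en-1-yl)benzaldehyde
Product: 9 (E)-1-[2-fluoro-4,6-bis(allyloxy)phenyl]-3-[3,4-bis(allyloxy)-5-(3-methylbut-2-en-1-yl)phenyl]prop-2-en-1-one
Conditions: KOH, EtOH, rt
Reagents that add atoms: none
Why: Claisen–Schmidt condensation in which only the ketone can enolize and dehydration of the aldol should give the (E)-chalcone.

Step 7
Reactants: 9 (E)-1-[2-fluoro-4,6-bis(allyloxy)phenyl]-3-[3,4-bis(allyloxy)-5-(3-methylbut-2-en-1-yl)phenyl]prop-2-en-1-one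
Product: 10 rac-trans-[2-fluoro-4,6-bis(allyloxy)phenyl]{(2R*,3S*)-3-[3,4-bis(allyloxy)-5-(3-methylbut-2-en-1-yl)phenyl]oxiran-2-yl}methanone
Conditions: 30% H2O2, NaOH (cat.), MeOH/THF, 0 °C to rt
Reagents that add atoms: hydrogen peroxide, OO
Why: Weitz–Scheffer nucleophilic epoxidation, in which hydroperoxide adds only to the enone and leaves the prenyl and allyl alkenes untouched, giving the trans epoxide as a racemate whose configuration is not needed.

Step 8
Reactants: 10 rac-trans-[2-fluoro-4,6-bis(allyloxy)phenyl]{(2R*,3S*)-3-[3,4-bis(allyloxy)-5-(3-methylbut-2-en-1-yl)phenyl]oxiran-2-yl}methanone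
Product: 12 5,7-bis(allyloxy)-3-[3,4-bis(allyloxy)-5-(3-methylbut-2-en-1-yl)phenyl]-4H-chromen-4-one, via 2-formyl deoxybenzoin 11 (not isolated)
Conditions: BF3·OEt2 (0.3 equiv), CH2Cl2, −20 to 0 °C; then K2CO3 (dry), DMF, CH2Cl2 distilled off, 60 °C
Reagents that add atoms: none
Why: BF3 opens the oxirane at the benzylic carbon, whose cation is stabilized by the C4' oxygen para to C1' of ring B, and the aroyl group then shifts from the neighbouring carbon (1,2-acyl shift, the House–Meinwald rearrangement of chalcone epoxides to 2-formyl deoxybenzoins); this makes the C3–C4 bond and turns the 1,3-diaryl chalcone chain into the 1,2-diaryl isoflavonoid chain of 11. The enolized formyl group of 11, whose oxygen is the former epoxide oxygen, is deprotonated by K2CO3 and displaces fluoride at C8a by addition–elimination, as in chromone syntheses from 2-fluoroaryl 1,3-dicarbonyl compounds, which makes the O1–C8a bond. Ring C closes as a six-membered ring in a 6-endo-trig conjugate addition–elimination (the C4a=C8a bond lies inside the new ring) through a Meisenheimer-type intermediate stabilized by the C4 carbonyl. No stereocentre is created, because C3 becomes trigonal; its configuration is set in step 9. The step needs acyl rather than hydride migration and ring closure rather than retro-Claisen loss of the formyl group: the electron-rich aroyl group and the well-stabilized cation should favour the acyl shift, and dry K2CO3 in DMF acting on a fluoride ortho to the ketone and meta to both allyloxy groups should favour closure. Substoichiometric BF3 at low temperature should leave the prenyl group and the allyl ethers intact.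

Step 9
Reactants: 12 5,7-bis(allyloxy)-3-[3,4-bis(allyloxy)-5-(3-methylbut-2-en-1-yl)phenyl]-4H-chromen-4-one
Product: 14 (3S,4S)-5,7-bis(allyloxy)-3-[3,4-bis(allyloxy)-5-(3-methylbut-2-en-1-yl)phenyl]chroman-4-ol (3,4-cis), via racemic isoflavanone 13 (not isolated)
Conditions: RuCl[(S,S)-TsDPEN](p-cymene) (2 mol%), HCO2H/Et3N (1:1.2), EtOAc, 40 °C
Reagents that add atoms: none
Why: Noyori–Ikariya asymmetric transfer hydrogenation with dynamic kinetic resolution, in which the ruthenium hydride first reduces C2=C3 to the isoflavanone 13, C3 epimerizes through the enol under Et3N, and the (S,S)-catalyst should deliver hydride to C4 of one enantiomer anti to the C3 aryl group, giving the cis (3S,4S)-alcohol by the CH/π model established for chromanones (the mirror-image catalyst is available if the sense is opposite).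

Step 10
Reactants: 14 (3S,4S)-5,7-bis(allyloxy)-3-[3,4-bis(allyloxy)-5-(3-methylbut-2-en-1-yl)phenyl]chroman-4-ol
Product: 15 (3S,4S)-5,7-bis(allyloxy)-3-[3,4-bis(allyloxy)-5-{[(2R)-3,3-dimethyloxiran-2-yl]methyl}phenyl]chroman-4-ol
Conditions: D-fructose-derived Shi ketone (1,2:4,5-di-O-isopropylidene-β-D-erythro-2,3-hexodiulo-2,6-pyranose, 30 mol%), Oxone (2KHSO5·KHSO4·K2SO4), K2CO3, Bu4NHSO4, MeCN/CH2(OMe)2/aq. Na2B4O7 buffer (pH 10.5), 0 °C
Reagents that add atoms: potassium peroxymonosulfate (active component of Oxone), [K+].[O-]S(=O)(=O)OO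
Why: Shi epoxidation, in which the chiral dioxirane should attack the electron-rich trisubstituted prenyl alkene far faster than the four monosubstituted allyl ethers, and the spiro transition state of the D-fructose-derived ketone should give the (R)-oxirane, while C3 cannot epimerize at pH 10.5 because C4 is an alcohol.

Step 11
Reactants: 15 (3S,4S)-5,7-bis(allyloxy)-3-[3,4-bis(allyloxy)-5-{[(2R)-3,3-dimethyloxiran-2-yl]methyl}phenyl]chroman-4-ol
Product: 16 (3S)-5,7-bis(allyloxy)-3-[3,4-bis(allyloxy)-5-{[(2R)-3,3-dimethyloxiran-2-yl]methyl}phenyl]chroman-4-one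
Conditions: Dess–Martin periodinane, NaHCO3, CH2Cl2, 0 °C to rt
Reagents that add atoms: none
Why: Dess–Martin oxidation of the benzylic alcohol under bicarbonate buffering, which is neither basic nor acidic enough to enolize the new α-aryl ketone or open the oxirane, so C3 should keep its (S) configuration.

Step 12
Reactants: 16 (3S)-5,7-bis(allyloxy)-3-[3,4-bis(allyloxy)-5-{[(2R)-3,3-dimethyloxiran-2-yl]methyl}phenyl]chroman-4-one
Product: 17 (3S)-3-[3,4-dihydroxy-5-{[(2R)-3,3-dimethyloxiran-2-yl]methyl}phenyl]-5,7-dihydroxychroman-4-one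
Conditions: Pd(PPh3)4 (10 mol%), N-methylaniline (8 equiv), degassed THF, rt
Reagents that add atoms: none
Why: Tsuji–Trost-type deallylation, in which zerovalent palladium ionizes each aryl allyl ether to a π-allyl complex and the weakly basic N-methylaniline captures the allyl group, so the phenols are released without base or acid and neither C3 epimerization nor attack of the C4' hydroxyl on the neighbouring oxirane should be triggered.

**Compound list**
1 | 5-fluorobenzene-1,3-diol | Oc1cc(O)cc(F)c1 | starting material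
2 | 1-(2-fluoro-4,6-dihydroxyphenyl)ethan-1-one | CC(=O)c1c(F)cc(O)cc1O | intermediate
3 | 1-[2-fluoro-4,6-bis(allyloxy)phenyl]ethan-1-one | CC(=O)c1c(F)cc(OCC=C)cc1OCC=C | intermediate
4 | 3-bromo-4,5-dihydroxybenzaldehyde | O=Cc1cc(O)c(O)c(Br)c1 | starting material
5 | 3-bromo-4,5-bis(tert-butyldimethylsilyloxy)benzaldehyde | O=Cc1cc(O[Si](C)(C)C(C)(C)C)c(O[Si](C)(C)C(C)(C)C)c(Br)c1 | intermediate
6 | 3,4-bis(tert-butyldimethylsilyloxy)-5-(3-methylbut-2-en-1-yl)benzaldehyde | O=Cc1cc(O[Si](C)(C)C(C)(C)C)c(O[Si](C)(C)C(C)(C)C)c(CC=C(C)C)c1 | intermediate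
7 | bis(tetrabutylammonium) 5-formyl-3-(3-methylbut-2-en-1-yl)benzene-1,2-diolate | O=Cc1cc([O-])c([O-])c(CC=C(C)C)c1.CCCC[N+](CCCC)(CCCC)CCCC.CCCC[N+](CCCC)(CCCC)CCCC | intermediate
8 | 3,4-bis(allyloxy)-5-(3-methylbut-2-en-1-yl)benzaldehyde | O=Cc1cc(OCC=C)c(OCC=C)c(CC=C(C)C)c1 | intermediate
9 | (E)-1-[2-fluoro-4,6-bis(allyloxy)phenyl]-3-[3,4-bis(allyloxy)-5-(3-methylbut-2-en-1-yl)phenyl]prop-2-en-1-one | O=C(/C=C/c1cc(OCC=C)c(OCC=C)c(CC=C(C)C)c1)c1c(F)cc(OCC=C)cc1OCC=C | intermediate
10 | rac-trans-[2-fluoro-4,6-bis(allyloxy)phenyl]{(2R*,3S*)-3-[3,4-bis(allyloxy)-5-(3-methylbut-2-en-1-yl)phenyl]oxiran-2-yl}methanone (one enantiomer drawn) | O=C(c1c(F)cc(OCC=C)cc1OCC=C)[C@H]1O[C@@H]1c1cc(OCC=C)c(OCC=C)c(CC=C(C)C)c1 | intermediate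
11 | 3-[2-fluoro-4,6-bis(allyloxy)phenyl]-2-[3,4-bis(allyloxy)-5-(3-methylbut-2-en-1-yl)phenyl]-3-oxopropanal (2-formyl deoxybenzoin, enolized) | O=CC(c1cc(OCC=C)c(OCC=C)c(CC=C(C)C)c1)C(=O)c1c(F)cc(OCC=C)cc1OCC=C | intermediate
12 | 5,7-bis(allyloxy)-3-[3,4-bis(allyloxy)-5-(3-methylbut-2-en-1-yl)phenyl]-4H-chromen-4-one | O=c1c(-c2cc(OCC=C)c(OCC=C)c(CC=C(C)C)c2)coc2cc(OCC=C)cc(OCC=C)c12 | intermediate
13 | rac-5,7-bis(allyloxy)-3-[3,4-bis(allyloxy)-5-(3-methylbut-2-en-1-yl)phenyl]chroman-4-one | O=C1c2c(OCC=C)cc(OCC=C)cc2OCC1c1cc(OCC=C)c(OCC=C)c(CC=C(C)C)c1 | intermediate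
14 | (3S,4S)-5,7-bis(allyloxy)-3-[3,4-bis(allyloxy)-5-(3-methylbut-2-en-1-yl)phenyl]chroman-4-ol | CC(C)=CCc1cc([C@H]2COc3cc(OCC=C)cc(OCC=C)c3[C@H]2O)cc(OCC=C)c1OCC=C | intermediate
15 | (3S,4S)-5,7-bis(allyloxy)-3-[3,4-bis(allyloxy)-5-{[(2R)-3,3-dimethyloxiran-2-yl]methyl}phenyl]chroman-4-ol | CC1(C)O[C@@H]1Cc1cc([C@H]2COc3cc(OCC=C)cc(OCC=C)c3[C@H]2O)cc(OCC=C)c1OCC=C | intermediate
16 | (3S)-5,7-bis(allyloxy)-3-[3,4-bis(allyloxy)-5-{[(2R)-3,3-dimethyloxiran-2-yl]methyl}phenyl]chroman-4-one | CC1(C)O[C@@H]1Cc1cc([C@H]2COc3cc(OCC=C)cc(OCC=C)c3C2=O)cc(OCC=C)c1OCC=C | intermediate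
17 | (3S)-3-[3,4-dihydroxy-5-{[(2R)-3,3-dimethyloxiran-2-yl]methyl}phenyl]-5,7-dihydroxychroman-4-one | CC1(C)O[C@@H]1Cc1cc([C@H]2COc3cc(O)cc(O)c3C2=O)cc(O)c1O | target

**Count**
Total steps: 12. Longest linear sequence: 10 steps (4 to 17, steps 3–12).

**Steps most likely to fail**

Step 8. The formyl group may be lost by retro-Claisen cleavage before the ring closes, or fluoride displacement may be slow. The fallback sets out from 10 and returns at 12. Compound 10 would be rearranged with BF3·OEt2 as before and the crude product cleaved on purpose with aqueous KOH to the deoxybenzoin 1-[2-fluoro-4,6-bis(allyloxy)phenyl]-2-[3,4-bis(allyloxy)-5-(3-methylbut-2-en-1-yl)phenyl]ethan-1-one F1. Claisen formylation of F1 with ethyl formate and NaH in dry THF would then regenerate 11 as its anhydrous sodium enolate, with no water or carbonate present to cleave it, and warming in DMF should close it to 12.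

Step 9. Hydride transfer to the electron-rich C4 carbonyl next to the C5 allyloxy group may be slow, or the acid-labile benzylic alcohol may ionize in the formate medium, eroding conversion and selectivity. The fallback sets out from 12 and returns at 14. Conjugate reduction of 12 with LiBH(s-Bu)3 and trapping of the enolate with Me3SiCl would give the silyl enol ether 5,7-bis(allyloxy)-3-[3,4-bis(allyloxy)-5-(3-methylbut-2-en-1-yl)phenyl]-4-(trimethylsilyloxy)-2H-chromene F2. Enantioselective protonation of F2 with a BINOL-derived N-triflyl thiophosphoramide catalyst and phenol as proton source (catalyst enantiomer chosen by a trial) would give (3S)-5,7-bis(allyloxy)-3-[3,4-bis(allyloxy)-5-(3-methylbut-2-en-1-yl)phenyl]chroman-4-one F3. Reduction of F3 with LiBH(s-Bu)3 at −78 °C, with hydride adding anti to the aryl group, should give 14.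

Step 12. The C4' hydroxyl may open the neighbouring oxirane as it is freed, or slow cleavage of the hindered allyl ethers may allow C3 to epimerize. The fallback changes the protecting-group class; it sets out from 12 and returns at 17. Deallylation of 12 with Pd(PPh3)4 and N-methylaniline, where no oxirane or stereocentre is at risk, would give 5,7-dihydroxy-3-[3,4-dihydroxy-5-(3-methylbut-2-en-1-yl)phenyl]-4H-chromen-4-one F4. Silylation with TBSCl and imidazole would give 5,7-bis(tert-butyldimethylsilyloxy)-3-[3,4-bis(tert-butyldimethylsilyloxy)-5-(3-methylbut-2-en-1-yl)phenyl]-4H-chromen-4-one F5. The conditions of steps 9, 10 and 11 would then be repeated in this series: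
- step 9 conditions would give (3S,4S)-5,7-bis(tert-butyldimethylsilyloxy)-3-[3,4-bis(tert-butyldimethylsilyloxy)-5-(3-methylbut-2-en-1-yl)phenyl]chroman-4-ol F6;
- step 10 conditions would give (3S,4S)-5,7-bis(tert-butyldimethylsilyloxy)-3-[3,4-bis(tert-butyldimethylsilyloxy)-5-{[(2R)-3,3-dimethyloxiran-2-yl]methyl}phenyl]chroman-4-ol F7;
- step 11 conditions would give (3S)-5,7-bis(tert-butyldimethylsilyloxy)-3-[3,4-bis(tert-butyldimethylsilyloxy)-5-{[(2R)-3,3-dimethyloxiran-2-yl]methyl}phenyl]chroman-4-one F8.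

Desilylation of F8 with TBAF buffered with AcOH in THF at −20 °C should then give 17.

**Further compounds**
F1 | step 8 | 1-[2-fluoro-4,6-bis(allyloxy)phenyl]-2-[3,4-bis(allyloxy)-5-(3-methylbut-2-en-1-yl)phenyl]ethan-1-one | O=C(Cc1cc(OCC=C)c(OCC=C)c(CC=C(C)C)c1)c1c(F)cc(OCC=C)cc1OCC=C
F2 | step 9 | 5,7-bis(allyloxy)-3-[3,4-bis(allyloxy)-5-(3-methylbut-2-en-1-yl)phenyl]-4-(trimethylsilyloxy)-2H-chromene | C[Si](C)(C)OC1=C(c2cc(OCC=C)c(OCC=C)c(CC=C(C)C)c2)COc2cc(OCC=C)cc(OCC=C)c21
F3 | step 9 | (3S)-5,7-bis(allyloxy)-3-[3,4-bis(allyloxy)-5-(3-methylbut-2-en-1-yl)phenyl]chroman-4-one | CC(C)=CCc1cc([C@H]2COc3cc(OCC=C)cc(OCC=C)c3C2=O)cc(OCC=C)c1OCC=C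
F4 | step 12 | 5,7-dihydroxy-3-[3,4-dihydroxy-5-(3-methylbut-2-en-1-yl)phenyl]-4H-chromen-4-one | CC(C)=CCc1cc(-c2coc3cc(O)cc(O)c3c2=O)cc(O)c1O
F5 | step 12 | 5,7-bis(tert-butyldimethylsilyloxy)-3-[3,4-bis(tert-butyldimethylsilyloxy)-5-(3-methylbut-2-en-1-yl)phenyl]-4H-chromen-4-one | CC(C)=CCc1cc(-c2coc3cc(O[Si](C)(C)C(C)(C)C)cc(O[Si](C)(C)C(C)(C)C)c3c2=O)cc(O[Si](C)(C)C(C)(C)C)c1O[Si](C)(C)C(C)(C)C
F6 | step 12 | (3S,4S)-5,7-bis(tert-butyldimethylsilyloxy)-3-[3,4-bis(tert-butyldimethylsilyloxy)-5-(3-methylbut-2-en-1-yl)phenyl]chroman-4-ol | CC(C)=CCc1cc([C@H]2COc3cc(O[Si](C)(C)C(C)(C)C)cc(O[Si](C)(C)C(C)(C)C)c3[C@H]2O)cc(O[Si](C)(C)C(C)(C)C)c1O[Si](C)(C)C(C)(C)C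
F7 | step 12 | (3S,4S)-5,7-bis(tert-butyldimethylsilyloxy)-3-[3,4-bis(tert-butyldimethylsilyloxy)-5-{[(2R)-3,3-dimethyloxiran-2-yl]methyl}phenyl]chroman-4-ol | CC1(C)O[C@@H]1Cc1cc([C@H]2COc3cc(O[Si](C)(C)C(C)(C)C)cc(O[Si](C)(C)C(C)(C)C)c3[C@H]2O)cc(O[Si](C)(C)C(C)(C)C)c1O[Si](C)(C)C(C)(C)C
F8 | step 12 | (3S)-5,7-bis(tert-butyldimethylsilyloxy)-3-[3,4-bis(tert-butyldimethylsilyloxy)-5-{[(2R)-3,3-dimethyloxiran-2-yl]methyl}phenyl]chroman-4-one | CC1(C)O[C@@H]1Cc1cc([C@H]2COc3cc(O[Si](C)(C)C(C)(C)C)cc(O[Si](C)(C)C(C)(C)C)c3C2=O)cc(O[Si](C)(C)C(C)(C)C)c1O[Si](C)(C)C(C)(C)C
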